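**Strategy.** Everything rests on cutting the cyclohexenone ring (C1 carbonyl, C2 methyl carbon, C3 chain-bearing carbon, C4 gem-dimethyl carbon, C5, C6) into ethyl vinyl ketone and an isopropyl ketone: quaternary C4 is the α-carbon and C3 the carbonyl carbon of that ketone, so the ring is a Robinson retron. One annulation, run last, forms C4–C5 and C2=C3, closes the carbocycle and delivers the natural product. Its precursor, ketone 22, already carries the complete 1,2-dioxane: the propanoate carbon and dioxane C3 come from an Evans aldol (C3 then inverted by hydroperoxide SN2), and quaternary C6 from a chair-controlled 6-endo peroxymercuration of a Z-trisubstituted alkene.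

Key step: step 13

Remark: 2-methoxyprop-2-yl hydroperoxide (step 7) is taken as a reagent made in one operation from 2-methoxypropene and H2O2; the dioxane is numbered O1, O2, C3 (propanoate-bearing) to C6 (quaternary), and the C6 descriptor switches between R and S along the route only through CIP priority changes in the side chain, not through any change at the centre.

Step 1
Reactants: 1 5-bromo-2-methylpent-2-ene; 2 propyne; 3 oxirane
Product: 6 (3Z)-4,8-dimethylnona-3,7-dien-1-ol, via Grignard reagent 4 (not isolated), via alkenylcopper reagent 5 (not isolated)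
Conditions: Mg, THF; CuBr·SMe2, Et2O/Me2S, −45 °C; propyne, −25 °C; oxirane, −78 → 0 °C; aq NH4Cl
Reagents that add atoms: none
Why: Normant carbocupration adds the alkylcopper reagent syn across propyne, so the homoprenyl group and monovalent copper end up cis, and the alkenylcopper opens oxirane with retention of the alkene geometry to give the Z-trisubstituted homoallylic alcohol.

Step 2
Reactants: 6 (3Z)-4,8-dimethylnona-3,7-dien-1-ol
Product: 7 (3Z)-4,8-dimethylnona-3,7-dienal
Conditions: Dess–Martin periodinane, pyridine, CH2Cl2, 0 °C; used crude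
Reagents that add atoms: none
Why: Dess–Martin oxidation under buffered, non-basic conditions should give the β,γ-unsaturated aldehyde without migration of the alkene into conjugation.

Step 3
Reactants: 7 (3Z)-4,8-dimethylnona-3,7-dienal; 8 (4R)-4-benzyl-3-propanoyl-1,3-oxazolidin-2-one
Product: 10 (4R)-4-benzyl-3-[(2R,3S,5Z)-3-hydroxy-2,6,10-trimethylundeca-5,9-dienoyl]-1,3-oxazolidin-2-one, via boron enolate 9 (not isolated)
Conditions: Bu2BOTf, iPr2NEt, CH2Cl2, −78 → 0 °C; then 7, −78 → 0 °C; pH 7 buffer, MeOH
Reagents that add atoms: none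
Why: Evans syn aldol reaction, in which the Z boron enolate reacts through a Zimmerman–Traxler chair and the benzyl group of the (R)-auxiliary shields one enolate face, so the syn (2R,3S) adduct should form with high selectivity.

Step 4
Reactants: 10 (4R)-4-benzyl-3-[(2R,3S,5Z)-3-hydroxy-2,6,10-trimethylundeca-5,9-dienoyl]-1,3-oxazolidin-2-one
Product: 11 (2S,3S,5Z)-2,6,10-trimethylundeca-5,9-diene-1,3-diol
Conditions: LiBH4, MeOH (1 equiv), Et2O, 0 °C
Reagents that add atoms: none
Why: Reductive removal of the oxazolidinone with LiBH4 gives the primary alcohol without touching either stereocentre or the alkenes (the C2 descriptor changes by priority only).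

Step 5
Reactants: 11 (2S,3S,5Z)-2,6,10-trimethylundeca-5,9-diene-1,3-diol
Product: 12 (2S,3S,5Z)-1-{[tert-butyl(diphenyl)silyl]oxy}-2,6,10-trimethylundeca-5,9-dien-3-ol
Conditions: TBDPSCl, imidazole, CH2Cl2, 0 °C
Reagents that add atoms: tert-butyl(chloro)diphenylsilane CC(C)(C)[Si](Cl)(c1ccccc1)c1ccccc1
Why: Silylation with the bulky chlorosilane is selective for the primary hydroxyl, which masks the future carboxyl carbon at a level that cannot undergo β-elimination in step 7.

Step 6
Reactants: 12 (2S,3S,5Z)-1-{[tert-butyl(diphenyl)silyl]oxy}-2,6,10-trimethylundeca-5,9-dien-3-ol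
Product: 13 (2S,3S,5Z)-1-{[tert-butyl(diphenyl)silyl]oxy}-2,6,10-trimethylundeca-5,9-dien-3-yl methanesulfonate
Conditions: MsCl, Et3N, CH2Cl2, 0 °C
Reagents that add atoms: methanesulfonyl chloride CS(Cl)(=O)=O
Why: Sulfonylation of the secondary alcohol proceeds with retention and turns C3 into an SN2 electrophile.

Step 7
Reactants: 13 (2S,3S,5Z)-1-{[tert-butyl(diphenyl)silyl]oxy}-2,6,10-trimethylundeca-5,9-dien-3-yl methanesulfonate
Product: 15 tert-butyl{[(2S,3R,5Z)-3-hydroperoxy-2,6,10-trimethylundeca-5,9-dien-1-yl]oxy}diphenylsilane, via peroxyketal 14 (not isolated)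
Conditions: 2-methoxyprop-2-yl hydroperoxide, CsOH·H2O, DMF, 0 °C → rt; then AcOH/THF/H2O, rt
Reagents that add atoms: 2-methoxyprop-2-yl hydroperoxide COC(C)(C)OO
Why: Alkylation of a hydroperoxide, in which the caesium salt of the ketal-protected hydroperoxide displaces the secondary methanesulfonate by SN2 with inversion (3S to 3R), and mild aqueous acid then hydrolyses the perketal to the free hydroperoxide without touching the silyl ether.

Step 8
Reactants: 15 tert-butyl{[(2S,3R,5Z)-3-hydroperoxy-2,6,10-trimethylundeca-5,9-dien-1-yl]oxy}diphenylsilane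
Product: 17 tert-butyl{(2S)-2-[(3R,6R)-6-methyl-6-(4-methylpent-3-en-1-yl)-1,2-dioxan-3-yl]propoxy}diphenylsilane, via organomercurial 16 (not isolated)
Conditions: Hg(OAc)2 (1.05 equiv), CH2Cl2, 0 °C; then NaBH4, aq NaOH, 0 °C
Reagents that add atoms: none
Why: Cycloperoxymercuration then hydride demercuration, in which divalent mercury activates the proximal alkene and the hydroperoxide attacks its tertiary carbon (6-endo, Markovnikov, anti addition) through a chair with the C3 substituent equatorial, where the Z geometry forces the homoprenyl group axial and the methyl group equatorial at C6, so the (6R) centre with the chain cis to the C3 substituent should result before NaBH4 replaces mercury by hydrogen.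

Step 9
Reactants: 17 tert-butyl{(2S)-2-[(3R,6R)-6-methyl-6-(4-methylpent-3-en-1-yl)-1,2-dioxan-3-yl]propoxy}diphenylsilane
Product: 18 (2S)-2-[(3R,6R)-6-methyl-6-(4-methylpent-3-en-1-yl)-1,2-dioxan-3-yl]propan-1-ol
Conditions: HF·pyridine, pyridine, THF, 0 °C → rt
Reagents that add atoms: none
Why: Fluoride cleavage of the silyl ether under buffered conditions leaves the dialkyl peroxide and the alkene untouched.

Step 10
Reactants: 18 (2S)-2-[(3R,6R)-6-methyl-6-(4-methylpent-3-en-1-yl)-1,2-dioxan-3-yl]propan-1-ol
Product: 20 methyl (2R)-2-[(3R,6R)-6-methyl-6-(4-methylpent-3-en-1-yl)-1,2-dioxan-3-yl]propanoate, via carboxylic acid 19 (not isolated)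
Conditions: TEMPO (cat.), PhI(OAc)2, MeCN/H2O, rt; then TMSCHN2, MeOH/toluene, 0 °C
Reagents that add atoms: water O; (trimethylsilyl)diazomethane C[Si](C)(C)C=[N+]=[N-]
Why: Oxoammonium oxidation takes the primary alcohol through the aldehyde hydrate to the acid under near-neutral conditions that should not epimerise C2 or open the β-peroxy system, and diazoalkane esterification needs no base.

Step 11
Reactants: 20 methyl (2R)-2-[(3R,6R)-6-methyl-6-(4-methylpent-3-en-1-yl)-1,2-dioxan-3-yl]propanoate
Product: 21 methyl (2R)-2-[(3R,6R)-6-[2-(3,3-dimethyloxiran-2-yl)ethyl]-6-methyl-1,2-dioxan-3-yl]propanoate (both epimers at the oxirane carbon)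
Conditions: mCPBA, CH2Cl2, 0 °C; aq NaHCO3 work-up
Reagents that add atoms: 3-chloroperbenzoic acid OOC(=O)c1cccc(Cl)c1
Why: Prilezhaev epoxidation of the only remaining alkene, whose new oxirane stereocentre is unselective but is destroyed in step 12.

Step 12
Reactants: 21 methyl (2R)-2-[(3R,6R)-6-[2-(3,3-dimethyloxiran-2-yl)ethyl]-6-methyl-1,2-dioxan-3-yl]propanoate
Product: 22 methyl (2R)-2-[(3R,6S)-6-methyl-6-(4-methyl-3-oxopentyl)-1,2-dioxan-3-yl]propanoate
Conditions: BF3·OEt2 (cat.), CH2Cl2, −78 °C
Reagents that add atoms: none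
Why: Meinwald rearrangement, in which the Lewis acid opens the trisubstituted epoxide at the tertiary carbon and a 1,2-hydride shift gives the isopropyl ketone, with both oxirane epimers converging on one product.

Step 13
Reactants: 22 methyl (2R)-2-[(3R,6S)-6-methyl-6-(4-methyl-3-oxopentyl)-1,2-dioxan-3-yl]propanoate; 23 pent-1-en-3-one
Product: 25 diacarperoxide A, via diketone 24 (not isolated)
Conditions: 23 (1.5 equiv), TfOH (5 mol %), CH2Cl2, 0 °C → rt; evaporate; pyrrolidine (30 mol %), AcOH, toluene, 50 °C
Reagents that add atoms: none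
Why: Catalytic TfOH converts ketone 22 into its more substituted (tetrasubstituted) enol, which adds to protonated ethyl vinyl ketone and so forms C4–C5 and the quaternary gem-dimethyl carbon; pyrrolidine then condenses only with the unhindered ethyl ketone of 24, and the enamine carbon C2 attacks the C3 carbonyl, followed by loss of water and hydrolysis to the conjugated enone. The closest known reaction is the Robinson annulation in its acid-catalysed Michael form (as with 2-methylcyclohexanone and vinyl ketones) joined to an enamine aldol condensation of the Hajos–Parrish kind, in which a ketone next to a quaternary carbon is likewise the acceptor. The one ring is closed in the 6-(enolendo)-exo-trig mode. No stereocentre is formed, and the three existing ones lie outside the reacting atoms and should not be epimerised by catalytic acid or by pyrrolidinium acetate. Two regioselectivities are needed: Michael addition at the methine and not at the methylene α-carbon, secured by the preference of acid catalysis for the more substituted enol, and aldol closure of C2 onto C3 and not of the chain methylene onto the C1 carbonyl, secured because a secondary amine forms an enamine only at the unhindered ketone while the neopentyl-type C3 ketone stays a pure acceptor. The dialkyl peroxide and the methyl ester are expected to tolerate both catalyst systems, since neither a strong base (Kornblum–DeLaMare cleavage, retro-oxa-Michael) nor a reducing agent is present.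

**Compound list**

1 | 5-bromo-2-methylpent-2-ene | CC(C)=CCCBr | starting material
2 | propyne | CC#C | starting material
3 | oxirane | C1CO1 | starting material
4 | (4-methylpent-3-en-1-yl)magnesium bromide | CC(C)=CCC[Mg]Br | intermediate
5 | [(1Z)-2,6-dimethylhepta-1,5-dien-1-yl]copper (as its MgBr2 complex) | [Cu]/C=C(\CCC=C(C)C)C | intermediate
6 | (3Z)-4,8-dimethylnona-3,7-dien-1-ol | OCC/C=C(\CCC=C(C)C)C | intermediate
7 | (3Z)-4,8-dimethylnona-3,7-dienal | O=CC/C=C(\CCC=C(C)C)C | intermediate
8 | (4R)-4-benzyl-3-propanoyl-1,3-oxazolidin-2-one | CCC(=O)N1[C@H](Cc2ccccc2)COC1=O | starting material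
9 | dibutylboron Z-enolate of 8 | C/C=C(\OB(CCCC)CCCC)N1[C@H](Cc2ccccc2)COC1=O | intermediate
10 | (4R)-4-benzyl-3-[(2R,3S,5Z)-3-hydroxy-2,6,10-trimethylundeca-5,9-dienoyl]-1,3-oxazolidin-2-one | O=C1OC[C@@H](Cc2ccccc2)N1C(=O)[C@H](C)[C@@H](O)C/C=C(\CCC=C(C)C)C | intermediate
11 | (2S,3S,5Z)-2,6,10-trimethylundeca-5,9-diene-1,3-diol | OC[C@H](C)[C@@H](O)C/C=C(\CCC=C(C)C)C | intermediate
12 | (2S,3S,5Z)-1-{[tert-butyl(diphenyl)silyl]oxy}-2,6,10-trimethylundeca-5,9-dien-3-ol | CC(C)(C)[Si](c1ccccc1)(c1ccccc1)OC[C@H](C)[C@@H](O)C/C=C(\CCC=C(C)C)C | intermediate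
13 | (2S,3S,5Z)-1-{[tert-butyl(diphenyl)silyl]oxy}-2,6,10-trimethylundeca-5,9-dien-3-yl methanesulfonate | CC(C)(C)[Si](c1ccccc1)(c1ccccc1)OC[C@H](C)[C@@H](OS(C)(=O)=O)C/C=C(\CCC=C(C)C)C | intermediate
14 | tert-butyl{[(2S,3R,5Z)-3-[(2-methoxypropan-2-yl)peroxy]-2,6,10-trimethylundeca-5,9-dien-1-yl]oxy}diphenylsilane | CC(C)(C)[Si](c1ccccc1)(c1ccccc1)OC[C@H](C)[C@H](OOC(C)(C)OC)C/C=C(\CCC=C(C)C)C | intermediate
15 | tert-butyl{[(2S,3R,5Z)-3-hydroperoxy-2,6,10-trimethylundeca-5,9-dien-1-yl]oxy}diphenylsilane | CC(C)(C)[Si](c1ccccc1)(c1ccccc1)OC[C@H](C)[C@H](OO)C/C=C(\CCC=C(C)C)C | intermediate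
16 | compound 17 carrying an acetoxymercury group at dioxane C5 (3R,5R,6R; mercury equatorial, cis to the homoprenyl chain) | CC(C)(C)[Si](c1ccccc1)(c1ccccc1)OC[C@H](C)[C@H]1C[C@@H]([Hg]OC(C)=O)[C@@](C)(CCC=C(C)C)OO1 | intermediate
17 | tert-butyl{(2S)-2-[(3R,6R)-6-methyl-6-(4-methylpent-3-en-1-yl)-1,2-dioxan-3-yl]propoxy}diphenylsilane | CC(C)(C)[Si](c1ccccc1)(c1ccccc1)OC[C@H](C)[C@H]1CC[C@@](C)(CCC=C(C)C)OO1 | intermediate
18 | (2S)-2-[(3R,6R)-6-methyl-6-(4-methylpent-3-en-1-yl)-1,2-dioxan-3-yl]propan-1-ol | OC[C@H](C)[C@H]1CC[C@@](C)(CCC=C(C)C)OO1 | intermediate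
19 | (2R)-2-[(3R,6R)-6-methyl-6-(4-methylpent-3-en-1-yl)-1,2-dioxan-3-yl]propanoic acid | OC(=O)[C@H](C)[C@H]1CC[C@@](C)(CCC=C(C)C)OO1 | intermediate
20 | methyl (2R)-2-[(3R,6R)-6-methyl-6-(4-methylpent-3-en-1-yl)-1,2-dioxan-3-yl]propanoate | COC(=O)[C@H](C)[C@H]1CC[C@@](C)(CCC=C(C)C)OO1 | intermediate
21 | methyl (2R)-2-[(3R,6R)-6-[2-(3,3-dimethyloxiran-2-yl)ethyl]-6-methyl-1,2-dioxan-3-yl]propanoate, both epimers at the oxirane carbon | COC(=O)[C@H](C)[C@H]1CC[C@@](C)(CCC2OC2(C)C)OO1 | intermediate
22 | methyl (2R)-2-[(3R,6S)-6-methyl-6-(4-methyl-3-oxopentyl)-1,2-dioxan-3-yl]propanoate | COC(=O)[C@H](C)[C@H]1CC[C@@](C)(CCC(=O)C(C)C)OO1 | intermediate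
23 | pent-1-en-3-one (ethyl vinyl ketone) | CCC(=O)C=C | starting material
24 | methyl (2R)-2-[(3R,6S)-6-(4,4-dimethyl-3,7-dioxononyl)-6-methyl-1,2-dioxan-3-yl]propanoate | COC(=O)[C@H](C)[C@H]1CC[C@@](C)(CCC(=O)C(C)(C)CCC(=O)CC)OO1 | intermediate
25 | diacarperoxide A, methyl (2R)-2-[(3R,6R)-6-methyl-6-[2-(2,6,6-trimethyl-3-oxocyclohex-1-en-1-yl)ethyl]-1,2-dioxan-3-yl]propanoate | COC(=O)[C@H](C)[C@H]1CC[C@@](C)(CCC2=C(C)C(=O)CCC2(C)C)OO1 | target

**Route length.** Total step count: 13. Longest linear sequence: 13 steps (all partners are commercial).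

**Steps most likely to fail**

Step 7. Elimination toward the allylic C4 hydrogens may outrun substitution at the β-branched secondary sulfonate, so that the C3 oxygen function is lost as a conjugated diene. The fallback sets out from diol 11 and returns at alcohol 18. Selective tosylation of the primary hydroxyl (TsCl, pyridine, 0 °C) gives the monotosylate F1, and KOtBu in THF closes it to the 2,3-disubstituted oxetane F2 with retention at both centres. Lewis-acid-mediated opening with ethereal H2O2 (TMSOTf cat., Et2O, −78 → 0 °C) should occur at the more substituted ring carbon with inversion and give the hydroperoxy alcohol F3. Cycloperoxymercuration and demercuration as in step 8 then lead directly to 18, so the silyl ether steps fall away.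

Step 8. The carbon radical formed during hydride demercuration may attack the O–O bond and open the ring; mercuration of the remote alkene and leakage through a twist-boat transition state may also erode yield and facial selectivity. The fallback sets out from hydroperoxide 15 and returns at 17. N-(Phenylseleno)phthalimide with camphorsulfonic acid (CH2Cl2, −78 °C) should cyclise 15 in the same 6-endo anti sense to the 5-phenylselanyl dioxane F4. H2O2/pyridine at 0 °C gives the selenoxide F5, which loses benzeneselenenic acid by syn elimination toward C4 (C6 carries no hydrogen) to give the 3,6-dihydro-1,2-dioxine F6. Diimide (potassium azodicarboxylate, AcOH, MeOH, 0 °C) should saturate the disubstituted ring alkene faster than the trisubstituted side-chain alkene and give 17 without any radical at C5.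

Step 13. Conjugate addition may go through the less substituted enol, the aldol closure may run in the other sense (chain methylene onto the ethyl ketone carbonyl), or the vinyl ketone may polymerise under acid. The fallback sets out from ketone 22 and returns at diketone 24. Equilibrating silylation (TMSOTf, Et3N, CH2Cl2, rt) gives the tetrasubstituted silyl enol ether F7, which is purified so that the nucleophilic carbon is fixed. Mukaiyama–Michael addition to 23 (BF3·OEt2, CH2Cl2, −78 °C) gives 24 as an isolated compound, and the amine-catalysed aldol condensation (pyrrolidine, AcOH, toluene, 50 °C) is then run on its own to 25.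

**Further compounds**

F1 | step 7 | (2S,3S,5Z)-3-hydroxy-2,6,10-trimethylundeca-5,9-dien-1-yl 4-methylbenzenesulfonate | Cc1ccc(cc1)S(=O)(=O)OC[C@H](C)[C@@H](O)C/C=C(\CCC=C(C)C)C
F2 | step 7 | (2S,3S)-2-[(2Z)-3,7-dimethylocta-2,6-dien-1-yl]-3-methyloxetane | C[C@H]1CO[C@H]1C/C=C(\CCC=C(C)C)C
F3 | step 7 | (2S,3R,5Z)-3-hydroperoxy-2,6,10-trimethylundeca-5,9-dien-1-ol | OC[C@H](C)[C@H](OO)C/C=C(\CCC=C(C)C)C
F4 | step 8 | compound 17 carrying a phenylselanyl group at dioxane C5 (3R,5R,6R) | CC(C)(C)[Si](c1ccccc1)(c1ccccc1)OC[C@H](C)[C@H]1C[C@@H]([Se]c2ccccc2)[C@@](C)(CCC=C(C)C)OO1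
F5 | step 8 | selenoxide of F4 | CC(C)(C)[Si](c1ccccc1)(c1ccccc1)OC[C@H](C)[C@H]1C[C@@H]([Se](=O)c2ccccc2)[C@@](C)(CCC=C(C)C)OO1
F6 | step 8 | tert-butyl{(2S)-2-[(3R,6R)-6-methyl-6-(4-methylpent-3-en-1-yl)-3,6-dihydro-1,2-dioxin-3-yl]propoxy}diphenylsilane | CC(C)(C)[Si](c1ccccc1)(c1ccccc1)OC[C@H](C)[C@H]1C=C[C@@](C)(CCC=C(C)C)OO1
F7 | step 13 | methyl (2R)-2-[(3R,6S)-6-methyl-6-{4-methyl-3-[(trimethylsilyl)oxy]pent-3-en-1-yl}-1,2-dioxan-3-yl]propanoate | COC(=O)[C@H](C)[C@H]1CC[C@@](C)(CCC(O[Si](C)(C)C)=C(C)C)OO1
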